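**Retrosynthetic overview**
- The pyranone ring, the only ring built, is closed last: O1–C2 cyclodehydration of a 2'-hydroxy-1,3-diketone after global debenzylation. The A ring is symmetric, so closure on either ortho hydroxyl gives the same flavone.
- Key C2–C3 disconnection of the 1,3-diketone: the B-ring aldehyde reacts as an acyl anion (NHC Breslow intermediate) with an A-ring α-chloroketone (enolonium-type a2 partner).
- The α-chloroketone comes from ortho-lithiation of 1,3,5-tris(benzyloxy)-2,4-dimethoxybenzene and a chloroacetyl Weinreb amide.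
- The pentaoxygenated arene comes from phloroglucinol tribenzyl ether by dibromination and copper-catalysed methoxylation.

Assumption: scaposin has no stereocentre, so the achiral structure in the SMILES is the target and no stereocontrol is needed; 1,3,5-tris(benzyloxy)benzene is taken as a catalogue compound.

**Route**

Step 1
Reactants: 1 1,3,5-tris(benzyloxy)benzene
Product: 2 2,4-dibromo-1,3,5-tris(benzyloxy)benzene
Conditions: NBS (2.05 equiv), CH2Cl2, −10 °C to rt, dark
Reagents that add atoms: N-bromosuccinimide, O=C1CCC(=O)N1Br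
Why: Electrophilic aromatic bromination; each ring CH is ortho/para to three alkoxy groups, so two equivalents of NBS brominate two of the three equivalent positions and the deactivation by each bromine lets the reaction stop at the dibromide.

Step 2
Reactants: 2 2,4-dibromo-1,3,5-tris(benzyloxy)benzene
Product: 3 1,3,5-tris(benzyloxy)-2,4-dimethoxybenzene
Conditions: NaOMe/MeOH (8 equiv), CuBr (30 mol %), EtOAc (cat.), DMF, 110 °C, N2
Reagents that add atoms: sodium methoxide, C[O-].[Na+]
Why: Copper-catalysed Ullmann-type methoxylation, which works on di-ortho-substituted electron-rich aryl bromides, replaces both bromines while the benzyl ethers are inert to methoxide.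

Step 3
Reactants: 3 1,3,5-tris(benzyloxy)-2,4-dimethoxybenzene; 4 2-chloro-N-methoxy-N-methylacetamide
Product: 7 2-chloro-1-[2,4,6-tris(benzyloxy)-3,5-dimethoxyphenyl]ethan-1-one, via aryllithium 5 (not isolated), via lithium hemiaminal alkoxide 6 (not isolated)
Conditions: n-BuLi (1.15 equiv), TMEDA, THF, −20 to 0 °C; cannulate into 4 (1.3 equiv), THF, −78 to −30 °C; cold 1 M HCl
Reagents that add atoms: none
Why: Directed ortho-metalation removes the only ring hydrogen, which sits between two benzyloxy groups, and the aryllithium adds once to the Weinreb amide because the chelated tetrahedral intermediate survives until the acidic quench (Weinreb ketone synthesis).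

Step 4
Reactants: 8 3-hydroxy-4,5-dimethoxybenzaldehyde
Product: 9 3-(benzyloxy)-4,5-dimethoxybenzaldehyde
Conditions: BnBr (1.1 equiv), K2CO3, DMF, rt
Reagents that add atoms: benzyl bromide, BrCc1ccccc1
Why: Williamson ether synthesis on the phenoxide; the aldehyde is untouched.

Step 5
Reactants: 9 3-(benzyloxy)-4,5-dimethoxybenzaldehyde; 7 2-chloro-1-[2,4,6-tris(benzyloxy)-3,5-dimethoxyphenyl]ethan-1-one
Product: 12 1-[3-(benzyloxy)-4,5-dimethoxyphenyl]-3-[2,4,6-tris(benzyloxy)-3,5-dimethoxyphenyl]propane-1,3-dione, via Breslow intermediate 10 (not isolated), via hydroxyalkyl thiazolium adduct 11 (not isolated)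
Conditions: 3-benzyl-5-(2-hydroxyethyl)-4-methylthiazolium chloride (20 mol %), Cs2CO3 (2.2 equiv), THF, 40 °C; 7 added over 4 h to 9 (1.5 equiv); aq. citric acid work-up
Reagents that add atoms: none
Why: Proposed new method: the thiazol-2-ylidene adds to aldehyde 9 and proton transfer gives Breslow intermediate 10, an acyl anion equivalent whose nucleophilic carbon displaces chloride from the SN2-activated CH2Cl of 7 (1,2-addition to that ketone is blocked by its two ortho benzyloxy groups) to give 11, which collapses to the 1,3-diketone and free carbene; the closest known reaction types are the Stetter reaction and NHC-catalysed nucleophilic acylation of alkyl halides and sulfonates by aldehydes.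

Step 6
Reactants: 12 1-[3-(benzyloxy)-4,5-dimethoxyphenyl]-3-[2,4,6-tris(benzyloxy)-3,5-dimethoxyphenyl]propane-1,3-dione
Product: 14 scaposin (5,7-dihydroxy-2-(3-hydroxy-4,5-dimethoxyphenyl)-6,8-dimethoxy-4H-chromen-4-one), via tetrahydroxy diketone 13 (not isolated)
Conditions: H2 (1 atm), 10% Pd/C, EtOAc–MeOH, rt; filter; then AcOH, cat. H2SO4, 90 °C
Reagents that add atoms: none
Why: Hydrogenolysis removes the four benzyl ethers and the 2'-hydroxy-1,3-diketone then undergoes acid-catalysed cyclodehydration (the closing step of the Baker–Venkataraman flavone synthesis); closure on either ortho hydroxyl of the symmetric A ring gives the same 5,7-dihydroxy-6,8-dimethoxy pattern and no stereocentre is formed.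

**Compound list**
1 | 1,3,5-tris(benzyloxy)benzene | c1ccc(COc2cc(OCc3ccccc3)cc(OCc3ccccc3)c2)cc1 | starting material
2 | 2,4-dibromo-1,3,5-tris(benzyloxy)benzene | Brc1c(OCc2ccccc2)cc(OCc2ccccc2)c(Br)c1OCc1ccccc1 | intermediate
3 | 1,3,5-tris(benzyloxy)-2,4-dimethoxybenzene | COc1c(OCc2ccccc2)cc(OCc2ccccc2)c(OC)c1OCc1ccccc1 | intermediate
4 | 2-chloro-N-methoxy-N-methylacetamide | CON(C)C(=O)CCl | starting material
5 | [2,4,6-tris(benzyloxy)-3,5-dimethoxyphenyl]lithium | [Li]c1c(OCc2ccccc2)c(OC)c(OCc2ccccc2)c(OC)c1OCc1ccccc1 | intermediate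
6 | lithium 2-chloro-1-[methoxy(methyl)amino]-1-[2,4,6-tris(benzyloxy)-3,5-dimethoxyphenyl]ethan-1-olate (racemic) | [Li]OC(CCl)(N(C)OC)c1c(OCc2ccccc2)c(OC)c(OCc2ccccc2)c(OC)c1OCc1ccccc1 | intermediate
7 | 2-chloro-1-[2,4,6-tris(benzyloxy)-3,5-dimethoxyphenyl]ethan-1-one | COc1c(OCc2ccccc2)c(C(=O)CCl)c(OCc2ccccc2)c(OC)c1OCc1ccccc1 | intermediate
8 | 3-hydroxy-4,5-dimethoxybenzaldehyde | COc1cc(C=O)cc(O)c1OC | starting material
9 | 3-(benzyloxy)-4,5-dimethoxybenzaldehyde | COc1cc(C=O)cc(OCc2ccccc2)c1OC | intermediate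
10 | [3-benzyl-5-(2-hydroxyethyl)-4-methyl-1,3-thiazol-2(3H)-ylidene][3-(benzyloxy)-4,5-dimethoxyphenyl]methanol (Breslow intermediate, alkene geometry undefined) | COc1cc(C(O)=C2SC(CCO)=C(C)N2Cc2ccccc2)cc(OCc2ccccc2)c1OC | intermediate
11 | 3-benzyl-2-{1-[3-(benzyloxy)-4,5-dimethoxyphenyl]-1-hydroxy-3-oxo-3-[2,4,6-tris(benzyloxy)-3,5-dimethoxyphenyl]propyl}-5-(2-hydroxyethyl)-4-methyl-1,3-thiazol-3-ium chloride (racemic) | COc1cc(C(O)(CC(=O)c2c(OCc3ccccc3)c(OC)c(OCc3ccccc3)c(OC)c2OCc2ccccc2)c2sc(CCO)c(C)[n+]2Cc2ccccc2)cc(OCc2ccccc2)c1OC.[Cl-] | intermediate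
12 | 1-[3-(benzyloxy)-4,5-dimethoxyphenyl]-3-[2,4,6-tris(benzyloxy)-3,5-dimethoxyphenyl]propane-1,3-dione | COc1cc(C(=O)CC(=O)c2c(OCc3ccccc3)c(OC)c(OCc3ccccc3)c(OC)c2OCc2ccccc2)cc(OCc2ccccc2)c1OC | intermediate
13 | 1-(3-hydroxy-4,5-dimethoxyphenyl)-3-(2,4,6-trihydroxy-3,5-dimethoxyphenyl)propane-1,3-dione | COc1cc(C(=O)CC(=O)c2c(O)c(OC)c(O)c(OC)c2O)cc(O)c1OC | intermediate
14 | scaposin, 5,7-dihydroxy-2-(3-hydroxy-4,5-dimethoxyphenyl)-6,8-dimethoxy-4H-chromen-4-one (achiral) | COc1cc(-c2cc(=O)c3c(O)c(OC)c(O)c(OC)c3o2)cc(O)c1OC | target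

**Step count**
Total: 6 steps. Longest linear sequence: 5 steps (steps 1, 2, 3, 5, 6).

**Three steps most likely to fail, with fallbacks**

Step 5 is the riskiest. The free carbene can be alkylated by 7, the aldehyde can undergo benzoin coupling, and the product enolate can be alkylated by a second molecule of 7. The fallback replaces the catalytic acyl anion by a stoichiometric dithiane anion and the enolisable chloroketone by an epoxide; it sets out from 7 and 9 and comes back at 12. Chloroketone 7 is reduced with NaBH4 in MeOH/THF at 0 °C to racemic 2-chloro-1-[2,4,6-tris(benzyloxy)-3,5-dimethoxyphenyl]ethan-1-ol F1. K2CO3 in MeOH closes this to racemic 2-[2,4,6-tris(benzyloxy)-3,5-dimethoxyphenyl]oxirane F2. Aldehyde 9 with propane-1,3-dithiol and BF3·OEt2 in CH2Cl2 gives 2-[3-(benzyloxy)-4,5-dimethoxyphenyl]-1,3-dithiane F3. Lithiation of F3 (n-BuLi, THF, −78 to −30 °C) and opening of F2 at its CH2 terminus gives racemic 2-{2-[3-(benzyloxy)-4,5-dimethoxyphenyl]-1,3-dithian-2-yl}-1-[2,4,6-tris(benzyloxy)-3,5-dimethoxyphenyl]ethan-1-ol F4. Dess–Martin oxidation gives 2-{2-[3-(benzyloxy)-4,5-dimethoxyphenyl]-1,3-dithian-2-yl}-1-[2,4,6-tris(benzyloxy)-3,5-dimethoxyphenyl]ethan-1-one F5. MeI/CaCO3 in aqueous MeCN then unmasks the second carbonyl to give 12.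

Step 3 is the second risk. Benzylic lithiation with [1,2]-Wittig rearrangement can compete with ring lithiation, and the hindered aryllithium may deprotonate 4 instead of adding. The fallback is an electrophilic route that sets out from 3 and comes back at 7 with no new compound: Friedel–Crafts chloroacetylation at the only free ring position with chloroacetyl chloride and SnCl4 in CH2Cl2 at −78 °C, quenched cold so that chelation-assisted loss of an ortho benzyl group does not set in.

Step 2 is the third risk. Both bromides are flanked by two benzyloxy groups, so hydrodebromination or incomplete exchange may occur. The fallback sets out from 2 and comes back at 3. Palladium-catalysed hydroxylation (Pd2(dba)3, tBuXPhos, KOH, dioxane/H2O, 100 °C, under argon) gives 2,4,6-tris(benzyloxy)benzene-1,3-diol F6, which is O-methylated with MeI and K2CO3 in acetone to give 3.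

**Further compounds**
F1 | step 5 | 2-chloro-1-[2,4,6-tris(benzyloxy)-3,5-dimethoxyphenyl]ethan-1-ol (racemic) | COc1c(OCc2ccccc2)c(C(O)CCl)c(OCc2ccccc2)c(OC)c1OCc1ccccc1
F2 | step 5 | 2-[2,4,6-tris(benzyloxy)-3,5-dimethoxyphenyl]oxirane (racemic) | COc1c(OCc2ccccc2)c(C2CO2)c(OCc2ccccc2)c(OC)c1OCc1ccccc1
F3 | step 5 | 2-[3-(benzyloxy)-4,5-dimethoxyphenyl]-1,3-dithiane | COc1cc(C2SCCCS2)cc(OCc2ccccc2)c1OC
F4 | step 5 | 2-{2-[3-(benzyloxy)-4,5-dimethoxyphenyl]-1,3-dithian-2-yl}-1-[2,4,6-tris(benzyloxy)-3,5-dimethoxyphenyl]ethan-1-ol (racemic) | COc1cc(C2(CC(O)c3c(OCc4ccccc4)c(OC)c(OCc4ccccc4)c(OC)c3OCc3ccccc3)SCCCS2)cc(OCc2ccccc2)c1OC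
F5 | step 5 | 2-{2-[3-(benzyloxy)-4,5-dimethoxyphenyl]-1,3-dithian-2-yl}-1-[2,4,6-tris(benzyloxy)-3,5-dimethoxyphenyl]ethan-1-one | COc1cc(C2(CC(=O)c3c(OCc4ccccc4)c(OC)c(OCc4ccccc4)c(OC)c3OCc3ccccc3)SCCCS2)cc(OCc2ccccc2)c1OC
F0 | step 3 | none | none
F6 | step 2 | 2,4,6-tris(benzyloxy)benzene-1,3-diol | Oc1c(OCc2ccccc2)cc(OCc2ccccc2)c(O)c1OCc1ccccc1
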